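Free catalyst and stray impurity vanish one for one, so their difference is an invariant while the poisoning rate per free catalyst, 2.81 /h, exceeds the partner's, 0.0171 /h.

left-handed substrate 0.050 M; partner 0.0300 M; protic impurity 1.00 mM; free catalyst 0.50 mM; stray impurity 0.53 mM; right-handed substrate 0.050 M; time 4.0 d

    partner + free catalyst + left-handed substrate → free catalyst + left-handed product (k1 = 9600 /M²/h)
    partner + free catalyst + right-handed substrate → free catalyst + right-handed product (k2 = 6000 /M²/h)
    free catalyst + stray impurity → spent catalyst A (k3 = 5300 /M/h)
    partner + free catalyst → spent catalyst B (k4 = 0.57 /M/h)
    partner + protic impurity → quenched reagent (k5 = 65 /M/h)

- how much left-handed product there is at 4.0 d, in percent of the left-handed substrate and right-handed substrate together charged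
- how much right-handed substrate there is at 4.0 d, in percent of the left-handed substrate and right-handed substrate together charged

**The measure.** The logarithm of the stray fraction left falls at 5300 /M/h times free catalyst, so that fall measures the catalyst's working life. While the substrates stand near their charge, the logarithm of the partner fraction falls nearly in proportion to it, and the logarithm of each substrate fraction falls in proportion to the partner consumed by turnover.

**What matters.** The last catalyst decays over 6.29 h, less than the run of 4.0 d, so an error in the time counts little. Protic impurity takes 3.33% of the partner, a small correction. The partner charge and the constants enter proportionally. The catalyst and stray charges need the most care, because their difference, 0.0300 mM, is less than either and stands inside the logarithm.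

**The number.** Stray impurity ends at a fraction 5.66%, so I get 2.87, the exposure. With substrates taken as charged, the unquenched partner keeps 65.5%. Turnover divides by the selectivity factor 1.60, leaving 88.4% of the left-handed substrate and 92.6% of the right-handed. I commit to y_P 5.80% and y_S 46.3%.

**The result.** The forecast says 5.5% and 46.5%: “the catalyst is killed within hours”. The flask gives 5.54% and 46.5%, a little from my figures. Its stray impurity stands at 6.98%, with spent catalyst B at 1.39% of the catalyst. That reading makes the exposure 2.66, and the same reckoning then leaves 89.1% of the left-handed substrate; the flask holds 89%.

**The neighbour.** With 3.2 × 10⁻⁴ M of stray impurity, catalyst exceeds stray by 0.180 mM, and the exposure grows with time to about 91.6. The partner's fraction left is then <0.001%, so I reckon y_P 15.0% and y_S 40.0%. The neighbour gives 17.3% and 38.3%, with 0.016% of its partner left.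

All constants are assumed; no experiment stands behind them.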